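**Assumption:** Melanocin F has no stereocentre, so the target is the achiral compound itself; the (S) centre carried from L-tyrosine in 3–10 is destroyed in step 5 and its integrity is irrelevant, and 13 is isolated as its imidazolium/sulfate inner salt, written in the neutral form of the target SMILES.

## Retrosynthetic overview

1. The aryl sulfate comes from phenol 12 by late O-sulfation; the phenol is carried as a benzyl ether until then.
2. The imidazole, the only ring made, comes from α-formamido ketone 9 and ammonia by cyclodehydration.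
3. The α-amino ketone 8 comes from β-keto ester 6 by acidolysis and decarboxylation.
4. The key C–C bond (imidazole carbon to the 4-methoxybenzylic carbon) comes from a crossed Claisen condensation of the lithium enolate of tert-butyl 4-methoxyphenylacetate with the acyl imidazolide of Boc-Tyr(Bzl)-OH.
5. Both benzene rings are bought; ring formation order: imidazole only (step 5).

## Route

Step 1
Reactants: 1 4-methoxyphenylacetic acid
Product: 2 tert-butyl 2-(4-methoxyphenyl)acetate
Conditions: tert-butyl 2,2,2-trichloroacetimidate (2.0 equiv), BF3·OEt2 (5 mol %), CH2Cl2–cyclohexane 1:2, 0 °C → rt, 16 h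
Reagents that add atoms: tert-butyl 2,2,2-trichloroacetimidate, CC(C)(C)OC(=N)C(Cl)(Cl)Cl (tert-butyl group)
Why: Acid-catalysed trichloroacetimidate esterification (tert-butyl cation transfer to the carboxylic acid) is mild and installs an ester that acid later removes together with the Boc group; no stereocentre is involved.

Step 2
Reactants: 3 N-Boc-O-benzyl-L-tyrosine; 2 tert-butyl 2-(4-methoxyphenyl)acetate
Product: 6 tert-butyl (2RS,4S)-5-[4-(benzyloxy)phenyl]-4-[(tert-butoxycarbonyl)amino]-2-(4-methoxyphenyl)-3-oxopentanoate, via Boc-Tyr(Bzl) imidazolide 4 (not isolated), via lithium ester enolate 5 (not isolated)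
Conditions: (a) 3, CDI (1.1 equiv), THF, 0 °C → rt, 1 h; (b) 2 (4.0 equiv), LiHMDS (1.0 M in THF, 4.1 equiv), THF, −78 °C, 45 min; (c) solution of 4 added to 5, −78 → −20 °C, 2 h; AcOH quench, aqueous work-up, chromatography (excess 2 recovered)
Reagents that add atoms: 1,1'-carbonyldiimidazole, O=C(n1ccnc1)n1ccnc1 (imidazol-1-yl group of intermediate 4 only); lithium hexamethyldisilazide, [Li+].C[Si](C)(C)[N-][Si](C)(C)C (Li of intermediate 5 only); no reagent atoms remain in 6
Why: Crossed Claisen condensation (C-acylation of an ester enolate by an N-acylimidazole) works because the imidazolide is far more electrophilic than the tert-butyl ester, excess enolate covers the N–H, imidazole and product protons, and the stabilised product enolate drives the reaction; the new C2 centre forms as an epimer mixture that is removed by decarboxylation in step 3.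

Step 3
Reactants: 6 tert-butyl (2RS,4S)-5-[4-(benzyloxy)phenyl]-4-[(tert-butoxycarbonyl)amino]-2-(4-methoxyphenyl)-3-oxopentanoate
Product: 8 (3S)-3-amino-4-[4-(benzyloxy)phenyl]-1-(4-methoxyphenyl)butan-2-one hydrochloride, via β-keto acid hydrochloride 7 (not isolated)
Conditions: 4 M HCl in 1,4-dioxane (20 equiv), rt, 12 h, then 50 °C, 1 h; evaporate, triturate with Et2O
Reagents that add atoms: hydrogen chloride, Cl (chloride of 7 and 8)
Why: Acidolysis (E1 loss of isobutene) removes the Boc group and the tert-butyl ester and the β-keto acid decarboxylates, while the amine stays protonated so it can neither lactamise to a tetramic acid nor dimerise to a dihydropyrazine; the benzyl and methyl aryl ethers are inert to HCl/dioxane.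

Step 4
Reactants: 8 (3S)-3-amino-4-[4-(benzyloxy)phenyl]-1-(4-methoxyphenyl)butan-2-one hydrochloride
Product: 9 N-[(2S)-1-[4-(benzyloxy)phenyl]-4-(4-methoxyphenyl)-3-oxobutan-2-yl]formamide
Conditions: HCO2Na (1.1 equiv), HCO2H, then Ac2O (3 equiv) at 0–10 °C → rt, 3 h
Reagents that add atoms: formic acid, O=CO (formyl group; transferred through acetic formic anhydride, CC(=O)OC=O, formed in the flask with Ac2O)
Why: N-Formylation by the mixed anhydride (formyl transfer is faster than acetyl transfer) traps the amine as formate releases it, so α-amino ketone self-condensation does not compete.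

Step 5
Reactants: 9 N-[(2S)-1-[4-(benzyloxy)phenyl]-4-(4-methoxyphenyl)-3-oxobutan-2-yl]formamide
Product: 11 4-[4-(benzyloxy)benzyl]-5-(4-methoxybenzyl)-1H-imidazole, via formamido ketimine 10 (not isolated)
Conditions: NH4OAc (15 equiv), AcOH, reflux, 3 h; aq. NH3 work-up
Reagents that add atoms: ammonium acetate, CC(=O)[O-].[NH4+] (second ring nitrogen)
Why: Cyclodehydration of an α-acylamino ketone with ammonia (Davidson-type imidazole synthesis) proceeds by ketimine formation, attack of the imine nitrogen on the formyl carbon and loss of two waters to the aromatic imidazole, which erases the stereocentre; the large excess of NH4OAc suppresses Robinson–Gabriel oxazole formation.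

Step 6
Reactants: 11 4-[4-(benzyloxy)benzyl]-5-(4-methoxybenzyl)-1H-imidazole
Product: 12 4-{[5-(4-methoxybenzyl)-1H-imidazol-4-yl]methyl}phenol
Conditions: H2 (1 atm), 10% Pd/C, MeOH–THF, AcOH (2 equiv), rt, 6 h; filter, NaHCO3 work-up
Reagents that add atoms: none
Why: Catalytic hydrogenolysis cleaves the benzyl aryl ether, while the methyl ether, the imidazole and the imidazolyl–CH2–aryl C–C bonds are inert at 1 atm H2.

Step 7
Reactants: 12 4-{[5-(4-methoxybenzyl)-1H-imidazol-4-yl]methyl}phenol
Product: 13 Melanocin F, 4-{[5-(4-methoxybenzyl)-1H-imidazol-4-yl]methyl}phenyl hydrogen sulfate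
Conditions: SO3·pyridine (2.5 equiv), pyridine, 0 °C → rt, 16 h; H2O, concentrate, pH 6–7, C18 reversed phase (H2O → MeOH), lyophilise
Reagents that add atoms: sulfur trioxide–pyridine complex, [O-]S(=O)(=O)[n+]1ccccc1 (SO3)
Why: O-Sulfation of the phenol by SO3 transfer from the pyridine complex gives the aryl sulfate monoester, isolated near neutral pH as the inner salt, and any N-sulfoimidazole adduct is a labile SO3 donor that hydrolyses on aqueous work-up.

## Compound list

1 | 4-methoxyphenylacetic acid | COc1ccc(CC(=O)O)cc1 | starting material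
2 | tert-butyl 2-(4-methoxyphenyl)acetate | COc1ccc(CC(=O)OC(C)(C)C)cc1 | intermediate
3 | N-Boc-O-benzyl-L-tyrosine, (S) | CC(C)(C)OC(=O)N[C@@H](Cc1ccc(OCc2ccccc2)cc1)C(=O)O | starting material
4 | tert-butyl N-[(2S)-3-[4-(benzyloxy)phenyl]-1-(1H-imidazol-1-yl)-1-oxopropan-2-yl]carbamate (acyl imidazolide, not isolated) | CC(C)(C)OC(=O)N[C@@H](Cc1ccc(OCc2ccccc2)cc1)C(=O)n1ccnc1 | intermediate
5 | lithium 1-tert-butoxy-2-(4-methoxyphenyl)ethen-1-olate (enolate of 2, geometry undefined and immaterial, not isolated) | [Li+].[O-]C(OC(C)(C)C)=Cc1ccc(OC)cc1 | intermediate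
6 | tert-butyl (2RS,4S)-5-[4-(benzyloxy)phenyl]-4-[(tert-butoxycarbonyl)amino]-2-(4-methoxyphenyl)-3-oxopentanoate (C2 epimer mixture) | CC(C)(C)OC(=O)N[C@@H](Cc1ccc(OCc2ccccc2)cc1)C(=O)C(C(=O)OC(C)(C)C)c1ccc(OC)cc1 | intermediate
7 | (4S)-4-amino-5-[4-(benzyloxy)phenyl]-2-(4-methoxyphenyl)-3-oxopentanoic acid hydrochloride (not isolated) | Cl.N[C@@H](Cc1ccc(OCc2ccccc2)cc1)C(=O)C(C(=O)O)c1ccc(OC)cc1 | intermediate
8 | (3S)-3-amino-4-[4-(benzyloxy)phenyl]-1-(4-methoxyphenyl)butan-2-one hydrochloride | Cl.N[C@@H](Cc1ccc(OCc2ccccc2)cc1)C(=O)Cc1ccc(OC)cc1 | intermediate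
9 | N-[(2S)-1-[4-(benzyloxy)phenyl]-4-(4-methoxyphenyl)-3-oxobutan-2-yl]formamide | O=CN[C@@H](Cc1ccc(OCc2ccccc2)cc1)C(=O)Cc1ccc(OC)cc1 | intermediate
10 | N-[(2S)-1-[4-(benzyloxy)phenyl]-3-imino-4-(4-methoxyphenyl)butan-2-yl]formamide (not isolated) | O=CN[C@@H](Cc1ccc(OCc2ccccc2)cc1)C(=N)Cc1ccc(OC)cc1 | intermediate
11 | 4-[4-(benzyloxy)benzyl]-5-(4-methoxybenzyl)-1H-imidazole | COc1ccc(Cc2[nH]cnc2Cc2ccc(OCc3ccccc3)cc2)cc1 | intermediate
12 | 4-{[5-(4-methoxybenzyl)-1H-imidazol-4-yl]methyl}phenol | COc1ccc(Cc2[nH]cnc2Cc2ccc(O)cc2)cc1 | intermediate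
13 | Melanocin F, 4-{[5-(4-methoxybenzyl)-1H-imidazol-4-yl]methyl}phenyl hydrogen sulfate (achiral) | COc1ccc(Cc2[nH]cnc2Cc2ccc(OS(=O)(=O)O)cc2)cc1 | target

## Summary

Total step count: 7.
Longest linear sequence: 7 steps (1 → 2 → 6 → 8 → 9 → 11 → 12 → 13); 6 steps from 3.

## Steps most likely to fail and fallbacks

**Step 2 (crossed Claisen).** The risks are proton transfer instead of C-acylation, low conversion with the stabilised hindered enolate, and oxazolone formation from the imidazolide. The fallback sets out from 3 and comes back at 6. Acid 3 is coupled with N,O-dimethylhydroxylamine hydrochloride (EDC·HCl, N-methylmorpholine, CH2Cl2) to the Weinreb amide F1. LiAlH4 (THF, 0 °C) reduces it to N-Boc-O-benzyl-L-tyrosinal F2. The aldehyde is added at −78 °C to the lithium ester enolate 5 (from 2 and LiHMDS) in an intermolecular aldol addition, giving the β-hydroxy ester F3 as an inconsequential diastereomer mixture. Dess–Martin periodinane (CH2Cl2, NaHCO3) oxidises it to 6.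

**Step 5 (imidazole cyclodehydration).** The risks are oxazole formation and incomplete condensation. The fallback sets out from 8, which also bypasses step 4, and comes back at 11. A Marckwald synthesis with KSCN (1.5 equiv, EtOH–H2O, 90 °C) converts 8 into the imidazole-2-thione F4. Oxidative desulfurisation with 30% H2O2 in AcOH (0 °C → rt, through the sulfinic acid and loss of SO2) then gives 11.

**Step 7 (sulfation and isolation of the zwitterion).** The risks are interference by the imidazole N–H, acid lability of the aryl sulfate, and purification of a very polar inner salt. The fallback sets out from 11 and comes back at 13. Imidazole 11 is N-protected with Boc2O (Et3N, cat. DMAP, MeCN) to the N-Boc imidazole F5 (either N-regioisomer serves; one is drawn). Hydrogenolysis (H2, Pd/C, EtOAc, no acid) gives the N-Boc phenol F6. Sulfation with SO3·NEt3 (DMF, 50 °C) gives the N-Boc aryl sulfate triethylammonium salt F7, a lipophilic ion pair that can be purified on silica. The N-Boc group is then removed with 7 M NH3 in MeOH at rt, and C18 chromatography at pH about 5 delivers 13.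

## Further compounds

F1 | step 2 | tert-butyl N-[(2S)-3-[4-(benzyloxy)phenyl]-1-[methoxy(methyl)amino]-1-oxopropan-2-yl]carbamate (Weinreb amide) | CC(C)(C)OC(=O)N[C@@H](Cc1ccc(OCc2ccccc2)cc1)C(=O)N(C)OC
F2 | step 2 | tert-butyl N-[(2S)-1-[4-(benzyloxy)phenyl]-3-oxopropan-2-yl]carbamate (N-Boc-O-benzyl-L-tyrosinal) | CC(C)(C)OC(=O)N[C@@H](Cc1ccc(OCc2ccccc2)cc1)C=O
F3 | step 2 | tert-butyl (4S)-5-[4-(benzyloxy)phenyl]-4-[(tert-butoxycarbonyl)amino]-3-hydroxy-2-(4-methoxyphenyl)pentanoate (mixture at C2 and C3) | CC(C)(C)OC(=O)N[C@@H](Cc1ccc(OCc2ccccc2)cc1)C(O)C(C(=O)OC(C)(C)C)c1ccc(OC)cc1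
F4 | step 5 | 4-[4-(benzyloxy)benzyl]-5-(4-methoxybenzyl)-1,3-dihydro-2H-imidazole-2-thione | COc1ccc(Cc2[nH]c(=S)[nH]c2Cc2ccc(OCc3ccccc3)cc2)cc1
F5 | step 7 | tert-butyl 4-[4-(benzyloxy)benzyl]-5-(4-methoxybenzyl)-1H-imidazole-1-carboxylate | COc1ccc(Cc2c(Cc3ccc(OCc4ccccc4)cc3)ncn2C(=O)OC(C)(C)C)cc1
F6 | step 7 | tert-butyl 4-(4-hydroxybenzyl)-5-(4-methoxybenzyl)-1H-imidazole-1-carboxylate | COc1ccc(Cc2c(Cc3ccc(O)cc3)ncn2C(=O)OC(C)(C)C)cc1
F7 | step 7 | triethylammonium 4-{[1-(tert-butoxycarbonyl)-5-(4-methoxybenzyl)-1H-imidazol-4-yl]methyl}phenyl sulfate | COc1ccc(Cc2c(Cc3ccc(OS(=O)(=O)[O-])cc3)ncn2C(=O)OC(C)(C)C)cc1.CC[NH+](CC)CC
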